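The route rests on breaking ring A at two bonds at once: the ring bond from the carbinol carbon to the alkylidene ring carbon and the bond from the exocyclic =CH to the first tether CH2. One nickel-catalysed alkylative cyclization of an acyclic ynal with the homoallylzinc iodide of finished ring B makes both, closing ring A, setting its carbinol centre and fixing the Z alkene. It exploits the ring A array C(quaternary)–CH(OH)–C(=CH–CH2), tether CH2 cis to the carbinol carbon, exactly the pattern left when an aldehyde carbon and an alkyl group add to the same face of a terminal alkyne. The precursor is an α-quaternary hept-6-ynal bearing methyl and a non-chelating silyloxymethyl group.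

Key step: step 13

Remarks on the chemistry (assumptions included)
- Reading of the target: two 3-alkylidene-2-hydroxy-1-methylcyclohexyl prenyl ketones joined by =CH–CH2–CH2–CH=, both alkenes Z. In ring A (1R,2R) the hydroxyl is cis to methyl; in ring B (1S,2R) it is trans to methyl and cis to the acyl group. The quaternary carbons have opposite sense and the rings differ in relative configuration, so one control element cannot serve both ring closures.
- Choice of controlling groups: an ester beside the aldehyde can be bridged to it by divalent zinc, which places the ester on the inner side and the hydroxyl cis to it. This is used for ring B (step 6) but is the wrong sense for ring A. The ring A ynal 18 therefore carries CH2OSiEt3 in place of an ester (same carbon skeleton and spatial arrangement; its descriptor is S only because CHO now outranks the neighbouring carbon).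
- Both ynals come from one hydroxy ester 7: oxidizing its CH2OH gives 8; silylating it and turning the ester into the aldehyde gives 18, of the opposite sense.
- Assumption: pig liver esterase gives the (R)-half-ester 4, the sense known for 2-alkyl-2-methylmalonates with long chains. The removable silyl cap lengthens the five-carbon chain, which alone lies where the enzyme discriminates poorly. With the opposite sense, 7 would be reached by reducing the acid (mixed anhydride, NaBH4) instead of the ester.
- Stoichiometry of step 17: the dialdehyde 24 has two formyl groups and each takes up one prenyl unit, so two equivalents of 1-chloro-3-methylbut-2-ene are consumed. One is entered as reactant 25, the other as the atom-adding reagent of that step.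

Step 1
Reactants: 1 dimethyl 2-methylmalonate; 2 (5-chloropent-1-yn-1-yl)trimethylsilane
Product: 3 dimethyl 2-methyl-2-[5-(trimethylsilyl)pent-4-yn-1-yl]malonate
Conditions: NaH, DMF, 0 °C; then 2, NaI (cat.), 60 °C
Reagents that add atoms: none
Why: Malonate alkylation: the sodium enolate displaces the primary chloride by SN2 with iodide catalysis (Finkelstein exchange in the flask) and builds the quaternary carbon that carries methyl, both future carbonyl carbons and the alkyne chain, whose silyl cap only serves the enzyme step.

Step 2
Reactants: 3 dimethyl 2-methyl-2-[5-(trimethylsilyl)pent-4-yn-1-yl]malonate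
Product: 4 (R)-2-(methoxycarbonyl)-2-methyl-7-(trimethylsilyl)hept-6-ynoic acid
Conditions: pig liver esterase, phosphate buffer pH 7.5, DMSO (10%), 25 °C, NaOH (pH-stat); then HCl to pH 2
Reagents that add atoms: water (SMILES O)
Why: Enzymatic desymmetrization: the esterase hydrolyses one of the two enantiotopic ester groups and thereby sets the quaternary stereocentre, the long silyl-capped chain and methyl being well differentiated in the active site, and the optical purity can be raised by one crystallization of the 1-phenylethylammonium salt.

Step 3
Reactants: 4 (R)-2-(methoxycarbonyl)-2-methyl-7-(trimethylsilyl)hept-6-ynoic acid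
Product: 6 (S)-2-(hydroxymethyl)-2-methylhept-6-ynoic acid, via C-silylated hydroxy acid 5 (not isolated)
Conditions: LiBEt3H, THF, −78 to 0 °C; then MeOH, K2CO3, 25 °C; then HCl to pH 3
Reagents that add atoms: none
Why: Chemoselective ester reduction with a trialkylborohydride (the first equivalent turns the acid into the inert lithium carboxylate) followed by base-mediated protodesilylation of the alkynylsilane in methanol; the stereocentre is not touched and only its descriptor changes.

Step 4
Reactants: 6 (S)-2-(hydroxymethyl)-2-methylhept-6-ynoic acid
Product: 7 methyl (S)-2-(hydroxymethyl)-2-methylhept-6-ynoate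
Conditions: MeI, KHCO3, DMF, 25 °C
Reagents that add atoms: iodomethane (SMILES CI)
Why: Carboxylate O-alkylation (SN2 esterification) under bicarbonate conditions too mild to alkylate the primary alcohol or deprotonate the alkyne gives the hydroxy ester from which both ynals branch.

Step 5
Reactants: 7 methyl (S)-2-(hydroxymethyl)-2-methylhept-6-ynoate
Product: 8 methyl (S)-2-formyl-2-methylhept-6-ynoate (ring B ynal)
Conditions: Dess–Martin periodinane, CH2Cl2, 25 °C
Reagents that add atoms: none
Why: Dess–Martin oxidation takes the neopentyl primary alcohol to the aldehyde and no further, and the product cannot enolize or racemize because its α-carbon is quaternary.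

Step 6
Reactants: 8 methyl (S)-2-formyl-2-methylhept-6-ynoate; 9 vinylmagnesium bromide
Product: 11 methyl (1S,2R,3Z)-2-hydroxy-1-methyl-3-(prop-2-en-1-ylidene)cyclohexane-1-carboxylate, via chloro(vinyl)zinc 10 (not isolated)
Conditions: CH2=CHMgBr, ZnCl2, THF, 0 °C; then Ni(COD)2 (10 mol%), 8, THF, 0 °C
Reagents that add atoms: none
Why: Nickel-catalysed alkylative cyclization of an alkynyl aldehyde with an organozinc reagent (6-exo-dig): zerovalent nickel couples aldehyde and alkyne, the vinyl group is delivered with retention to the former alkyne terminus so that it ends cis to the carbinol carbon (Z), and divalent zinc and magnesium salts bridging the formyl and ester carbonyls hold the ester on the inner, pseudo-axial side of the chair-like transition state with methyl pseudo-equatorial, so the hydroxyl should form cis to the ester and trans to methyl.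

Step 7
Reactants: 11 methyl (1S,2R,3Z)-2-hydroxy-1-methyl-3-(prop-2-en-1-ylidene)cyclohexane-1-carboxylate
Product: 12 methyl (1S,2R,3Z)-2-[(tert-butyldimethylsilyl)oxy]-1-methyl-3-(prop-2-en-1-ylidene)cyclohexane-1-carboxylate
Conditions: TBSOTf, 2,6-lutidine, CH2Cl2, −78 to 0 °C
Reagents that add atoms: tert-butyldimethylsilyl trifluoromethanesulfonate (SMILES CC(C)(C)[Si](C)(C)OS(=O)(=O)C(F)(F)F)
Why: Silyl ether formation with the silyl triflate and a hindered pyridine base protects the congested allylic carbinol for the hydroboration, zinc and later hydride and barium steps.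

Step 8
Reactants: 12 methyl (1S,2R,3Z)-2-[(tert-butyldimethylsilyl)oxy]-1-methyl-3-(prop-2-en-1-ylidene)cyclohexane-1-carboxylate
Product: 14 methyl (1S,2R,3Z)-2-[(tert-butyldimethylsilyl)oxy]-3-(3-hydroxypropylidene)-1-methylcyclohexane-1-carboxylate, via B-alkyl-9-BBN adduct 13 (not isolated)
Conditions: 9-BBN, THF, 0 to 25 °C; then NaOH, H2O2, 0 °C
Reagents that add atoms: hydrogen peroxide (SMILES OO)
Why: Hydroboration–oxidation with the bulky dialkylborane 9-BBN is selective for the terminal vinyl group of the diene and anti-Markovnikov, so boron and then hydroxyl end on the terminal carbon while the trisubstituted exocyclic alkene and the hindered ester are left alone.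

Step 9
Reactants: 14 methyl (1S,2R,3Z)-2-[(tert-butyldimethylsilyl)oxy]-3-(3-hydroxypropylidene)-1-methylcyclohexane-1-carboxylate
Product: 15 methyl (1S,2R,3Z)-2-[(tert-butyldimethylsilyl)oxy]-3-(3-iodopropylidene)-1-methylcyclohexane-1-carboxylate (ring B iodide)
Conditions: I2, PPh3, imidazole, CH2Cl2, 0 °C
Reagents that add atoms: iodine (SMILES II)
Why: Appel-type iodination: the primary alcohol is activated as its oxyphosphonium salt and displaced by iodide (SN2), giving the homoallylic iodide needed for zinc insertion without touching any stereocentre.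

Step 10
Reactants: 7 methyl (S)-2-(hydroxymethyl)-2-methylhept-6-ynoate
Product: 16 methyl (S)-2-methyl-2-{[(triethylsilyl)oxy]methyl}hept-6-ynoate
Conditions: Et3SiCl, imidazole, CH2Cl2, 0 to 25 °C
Reagents that add atoms: chlorotriethylsilane (SMILES CC[Si](Cl)(CC)CC)
Why: Silyl ether formation on the unhindered primary alcohol installs the non-chelating triethylsilyloxymethyl group that will steer the key step and that mild acid removes later.

Step 11
Reactants: 16 methyl (S)-2-methyl-2-{[(triethylsilyl)oxy]methyl}hept-6-ynoate
Product: 17 (R)-2-methyl-2-{[(triethylsilyl)oxy]methyl}hept-6-yn-1-ol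
Conditions: i-Bu2AlH, CH2Cl2, −78 to 0 °C; then aqueous potassium sodium tartrate (KNaC4H4O6)
Reagents that add atoms: none
Why: Ester reduction with a dialkylaluminium hydride takes the neopentyl methyl ester to the primary alcohol at low temperature, where neither the terminal alkyne nor the silyl ether reacts, and the neutral tartrate work-up avoids the alkoxide-mediated silyl shift between the two CH2O arms that would erode the optical purity.

Step 12
Reactants: 17 (R)-2-methyl-2-{[(triethylsilyl)oxy]methyl}hept-6-yn-1-ol
Product: 18 (S)-2-methyl-2-{[(triethylsilyl)oxy]methyl}hept-6-ynal (ring A ynal, fragment 1)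
Conditions: Dess–Martin periodinane, CH2Cl2, 25 °C
Reagents that add atoms: none
Why: Dess–Martin oxidation gives the non-enolizable α-quaternary aldehyde under near-neutral conditions that the primary triethylsilyl ether survives.

Step 13
Reactants: 15 ring B iodide; 18 ring A ynal
Product: 20 coupled ring A–ring B hydroxy ester (ring A carbinol free and cis to methyl; ring B carbinol silylated), via ring B homoallylzinc iodide 19 (not isolated)
Conditions: Zn, LiCl, THF, 35 °C (15 to 19, 1.5 equiv); then Ni(COD)2 (10 mol%), THF, 0 °C, slow addition of 18
Reagents that add atoms: none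
Why: Zinc inserts into the C–I bond of 15 to give 19 (fragment 2); zerovalent nickel then binds the aldehyde and the terminal alkyne of 18 and couples them oxidatively to a five-membered oxanickelacycle (this forms the carbinol–alkylidene bond and closes ring A in the 6-exo-dig mode), the homoallyl group passes from zinc to nickel, and reductive elimination bonds it to the former alkyne terminus with retention, so the tether CH2 ends cis to the carbinol carbon (Z). The closest known reaction type is the nickel-catalysed alkylative cyclization of alkynyl aldehydes with organozinc reagents. The new carbinol centre is set in the chair-like oxidative cyclization, where the C–O bond must lie pseudo-equatorial in the plane of the metallacycle and the larger CH2OSiEt3 group takes the pseudo-equatorial site, leaving methyl pseudo-axial and hence cis to the new hydroxyl. The step needs this facial selectivity and alkyl transfer in preference to β-hydride elimination: the silyl ether cannot bridge to zinc as an ester would (a chelate would reverse the sense), and phosphine-free nickel lets reductive elimination outrun β-hydride loss. The aldehyde on a quaternary carbon cannot enolize, and the ester, silyl ether and trisubstituted alkene of 19 are inert to an alkylzinc iodide.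

Step 14
Reactants: 20 coupled ring A–ring B hydroxy ester
Product: 21 coupled ester with both ring carbinols as TBS ethers and the primary triethylsilyl ether retained
Conditions: TBSOTf, 2,6-lutidine, CH2Cl2, −78 to 0 °C
Reagents that add atoms: tert-butyldimethylsilyl trifluoromethanesulfonate (SMILES CC(C)(C)[Si](C)(C)OS(=O)(=O)C(F)(F)F)
Why: Silyl ether formation with the silyl triflate masks the new ring A carbinol, so that the β-oxygenated aldehyde and ketone stages ahead cannot suffer retro-aldol cleavage, and leaves the primary triethylsilyl ether in place.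

Step 15
Reactants: 21 coupled bis-TBS ester
Product: 23 bis(hydroxymethyl) bis-TBS ether (diol), via ring B hydroxymethyl triethylsilyl ether 22 (not isolated)
Conditions: i-Bu2AlH, CH2Cl2, −78 to 0 °C; then 1 M HCl, THF, 0 °C
Reagents that add atoms: none
Why: Ester reduction with a dialkylaluminium hydride followed by acid hydrolysis of the primary triethylsilyl ether during the aqueous HCl work-up, which the two hindered secondary TBS ethers withstand, brings both future acyl carbons to the CH2OH level in one operation.

Step 16
Reactants: 23 bis(hydroxymethyl) bis-TBS ether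
Product: 24 dialdehyde bis-TBS ether
Conditions: Dess–Martin periodinane (2.5 equiv), CH2Cl2, 25 °C
Reagents that add atoms: none
Why: Dess–Martin oxidation of both neopentyl primary alcohols gives the dialdehyde, whose formyl groups sit on quaternary carbons and can neither enolize nor epimerize.

Step 17
Reactants: 24 dialdehyde bis-TBS ether; 25 1-chloro-3-methylbut-2-ene (first of the two equivalents consumed)
Product: 27 bis(homoallylic alcohol) bis-TBS ether (mixture at the two new carbinol carbons), via prenylbarium chloride 26 (not isolated)
Conditions: Ba (from BaI2 and Li biphenylide, LiC12H10), THF, 25 °C; 25 (2.4 equiv), −78 °C; then 24 (1.0 equiv), −78 °C; H2O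
Reagents that add atoms: second equivalent of 1-chloro-3-methylbut-2-ene (SMILES CC(C)=CCCl)
Why: Allylbarium addition to aldehydes, run with one prenylbarium chloride per formyl group so that each of the two aldehyde carbons gains one five-carbon unit: unlike prenyl magnesium, zinc or indium reagents, the barium reagent bonds through its unsubstituted CH2 terminus (α-attack, here reinforced by the neopentyl aldehydes, which disfavour the crowded γ-mode) and so gives the linear CH2CH=CMe2 adducts; the two new carbinol centres form as mixtures that converge in the next step.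

Step 18
Reactants: 27 bis(homoallylic alcohol) bis-TBS ether
Product: 28 bis(prenyl ketone) bis-TBS ether
Conditions: Dess–Martin periodinane (2.5 equiv), CH2Cl2, 25 °C
Reagents that add atoms: none
Why: Dess–Martin oxidation of the two secondary homoallylic alcohols gives the β,γ-unsaturated ketones under neutral conditions that do not move the double bonds into conjugation, and removes the two uncontrolled carbinol centres.

Step 19
Reactants: 28 bis(prenyl ketone) bis-TBS ether
Product: 29 target CNP0297042.3
Conditions: HF·pyridine, pyridine, THF, 0 to 25 °C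
Reagents that add atoms: none
Why: Fluoride-mediated desilylation with pyridine-buffered HF cleaves both secondary TBS ethers without the base that could open the β-hydroxy ketones by retro-aldol reaction or conjugate the β,γ-enones, and leaves all four stereocentres and both Z alkenes as set.

Compound list
1 | dimethyl 2-methylmalonate | COC(=O)C(C)C(=O)OC | starting material
2 | (5-chloropent-1-yn-1-yl)trimethylsilane | C[Si](C)(C)C#CCCCCl | starting material
3 | dimethyl 2-methyl-2-[5-(trimethylsilyl)pent-4-yn-1-yl]malonate | COC(=O)C(C)(CCCC#C[Si](C)(C)C)C(=O)OC | intermediate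
4 | (R)-2-(methoxycarbonyl)-2-methyl-7-(trimethylsilyl)hept-6-ynoic acid | OC(=O)[C@@](C(=O)OC)(C)CCCC#C[Si](C)(C)C | intermediate
5 | (S)-2-(hydroxymethyl)-2-methyl-7-(trimethylsilyl)hept-6-ynoic acid (not isolated) | OC(=O)[C@@](CO)(C)CCCC#C[Si](C)(C)C | intermediate
6 | (S)-2-(hydroxymethyl)-2-methylhept-6-ynoic acid | OC(=O)[C@@](CO)(C)CCCC#C | intermediate
7 | methyl (S)-2-(hydroxymethyl)-2-methylhept-6-ynoate | COC(=O)[C@@](CO)(C)CCCC#C | intermediate
8 | methyl (S)-2-formyl-2-methylhept-6-ynoate (ring B ynal) | COC(=O)[C@@](C=O)(C)CCCC#C | intermediate
9 | vinylmagnesium bromide | C=C[Mg]Br | starting material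
10 | chloro(vinyl)zinc (not isolated) | C=C[Zn]Cl | intermediate
11 | methyl (1S,2R,3Z)-2-hydroxy-1-methyl-3-(prop-2-en-1-ylidene)cyclohexane-1-carboxylate (hydroxyl cis to ester, trans to methyl) | C=C/C=C1/CCC[C@](C)(C(=O)OC)[C@@H]1O | intermediate
12 | methyl (1S,2R,3Z)-2-[(tert-butyldimethylsilyl)oxy]-1-methyl-3-(prop-2-en-1-ylidene)cyclohexane-1-carboxylate | C=C/C=C1/CCC[C@](C)(C(=O)OC)[C@@H]1O[Si](C)(C)C(C)(C)C | intermediate
13 | methyl (1S,2R,3Z)-3-[3-(9-borabicyclo[3.3.1]nonan-9-yl)propylidene]-2-[(tert-butyldimethylsilyl)oxy]-1-methylcyclohexane-1-carboxylate (not isolated) | C1CCC2CCCC1B2CC/C=C1/CCC[C@](C)(C(=O)OC)[C@@H]1O[Si](C)(C)C(C)(C)C | intermediate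
14 | methyl (1S,2R,3Z)-2-[(tert-butyldimethylsilyl)oxy]-3-(3-hydroxypropylidene)-1-methylcyclohexane-1-carboxylate | OCC/C=C1/CCC[C@](C)(C(=O)OC)[C@@H]1O[Si](C)(C)C(C)(C)C | intermediate
15 | methyl (1S,2R,3Z)-2-[(tert-butyldimethylsilyl)oxy]-3-(3-iodopropylidene)-1-methylcyclohexane-1-carboxylate (ring B iodide) | ICC/C=C1/CCC[C@](C)(C(=O)OC)[C@@H]1O[Si](C)(C)C(C)(C)C | intermediate
16 | methyl (S)-2-methyl-2-{[(triethylsilyl)oxy]methyl}hept-6-ynoate | COC(=O)[C@@](CO[Si](CC)(CC)CC)(C)CCCC#C | intermediate
17 | (R)-2-methyl-2-{[(triethylsilyl)oxy]methyl}hept-6-yn-1-ol | OC[C@@](CO[Si](CC)(CC)CC)(C)CCCC#C | intermediate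
18 | (S)-2-methyl-2-{[(triethylsilyl)oxy]methyl}hept-6-ynal (ring A ynal, fragment 1) | O=C[C@@](CO[Si](CC)(CC)CC)(C)CCCC#C | intermediate
19 | {3-[(1Z,2R,3S)-2-[(tert-butyldimethylsilyl)oxy]-3-(methoxycarbonyl)-3-methylcyclohexylidene]propyl}zinc iodide (ring B homoallylzinc iodide, fragment 2; not isolated) | I[Zn]CC/C=C1/CCC[C@](C)(C(=O)OC)[C@@H]1O[Si](C)(C)C(C)(C)C | intermediate
20 | methyl (1S,2R,3Z)-2-[(tert-butyldimethylsilyl)oxy]-3-{(4Z)-4-[(2R,3S)-2-hydroxy-3-methyl-3-{[(triethylsilyl)oxy]methyl}cyclohexylidene]butylidene}-1-methylcyclohexane-1-carboxylate (ring A hydroxyl cis to methyl) | CC[Si](CC)(CC)OC[C@]1(C)CCC/C(=C/CC/C=C2/CCC[C@](C)(C(=O)OC)[C@@H]2O[Si](C)(C)C(C)(C)C)[C@H]1O | intermediate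
21 | methyl (1S,2R,3Z)-2-[(tert-butyldimethylsilyl)oxy]-3-{(4Z)-4-[(2R,3S)-2-[(tert-butyldimethylsilyl)oxy]-3-methyl-3-{[(triethylsilyl)oxy]methyl}cyclohexylidene]butylidene}-1-methylcyclohexane-1-carboxylate | CC[Si](CC)(CC)OC[C@]1(C)CCC/C(=C/CC/C=C2/CCC[C@](C)(C(=O)OC)[C@@H]2O[Si](C)(C)C(C)(C)C)[C@H]1O[Si](C)(C)C(C)(C)C | intermediate
22 | analogue of 21 with the ring B ester reduced to CH2OH, ring A CH2OSiEt3 still in place (not isolated) | CC[Si](CC)(CC)OC[C@]1(C)CCC/C(=C/CC/C=C2/CCC[C@](C)(CO)[C@@H]2O[Si](C)(C)C(C)(C)C)[C@H]1O[Si](C)(C)C(C)(C)C | intermediate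
23 | diol: each ring carries CH2OH on its quaternary carbon and OTBS on its carbinol carbon (ring A OTBS cis to methyl, ring B OTBS trans to methyl; both alkenes Z) | OC[C@]1(C)CCC/C(=C/CC/C=C2/CCC[C@](C)(CO)[C@@H]2O[Si](C)(C)C(C)(C)C)[C@H]1O[Si](C)(C)C(C)(C)C | intermediate
24 | dialdehyde: as 23 with both CH2OH groups oxidized to CHO | O=C[C@]1(C)CCC/C(=C/CC/C=C2/CCC[C@](C)(C=O)[C@@H]2O[Si](C)(C)C(C)(C)C)[C@H]1O[Si](C)(C)C(C)(C)C | intermediate
25 | 1-chloro-3-methylbut-2-ene (prenyl chloride; two equivalents are consumed in step 17) | CC(C)=CCCl | starting material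
26 | (3-methylbut-2-en-1-yl)barium chloride (not isolated) | CC(C)=CC[Ba]Cl | intermediate
27 | bis(homoallylic alcohol): as 24 with each CHO converted to CH(OH)CH2CH=C(CH3)2, both new carbinol carbons as mixtures | CC(C)=CCC(O)[C@]1(C)CCC/C(=C/CC/C=C2/CCC[C@](C)(C(O)CC=C(C)C)[C@@H]2O[Si](C)(C)C(C)(C)C)[C@H]1O[Si](C)(C)C(C)(C)C | intermediate
28 | bis-TBS ether of the target (both ring carbinols silylated, both prenyl ketones in place) | CC(C)=CCC(=O)[C@]1(C)CCC/C(=C/CC/C=C2/CCC[C@](C)(C(=O)CC=C(C)C)[C@@H]2O[Si](C)(C)C(C)(C)C)[C@H]1O[Si](C)(C)C(C)(C)C | intermediate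
29 | 1-[(1R,2R,3Z)-2-hydroxy-3-{(4Z)-4-[(2R,3S)-2-hydroxy-3-methyl-3-(4-methylpent-3-enoyl)cyclohexylidene]butylidene}-1-methylcyclohexyl]-4-methylpent-3-en-1-one (CNP0297042.3) | CC(C)=CCC(=O)[C@]1(C)CCC/C(=C/CC/C=C2/CCC[C@](C)(C(=O)CC=C(C)C)[C@@H]2O)[C@H]1O | target

Total step count: 19 steps.
Longest linear sequence: 16 steps (steps 1 to 9, then 13 to 19); the ring A ynal branch (steps 10 to 12) leaves from 7.

Steps most likely to fail

Step 13 (key step). What may go wrong: poor facial selectivity in the oxidative cyclization, so that the hydroxyl forms trans to methyl; β-hydride elimination from the homoallylnickel intermediate is a second, less likely failure. The fallback moves the setting of the carbinol centre to a hydroxyl-directed reduction. It sets out from 18 and 15: the coupling is run as in step 13 and the mixture of 20 with its ring A carbinol epimer F1 is taken on together. Dess–Martin oxidation should give the ring A enone F2, and AcOH/THF/H2O should remove the primary triethylsilyl ether to give the hydroxymethyl enone F3. Me4NBH(OAc)3 in MeCN/AcOH at −20 °C (Evans–Saksena reduction) delivers hydride within the alkoxyborohydride from the face of the CH2OH group, so the ring A 1,3-diol F4 should carry the ring hydroxyl trans to CH2OH and cis to methyl. Et3SiCl and imidazole at −40 °C should silylate only the primary hydroxyl and return 20.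

Step 6. What may go wrong: poor facial selectivity if zinc chelation of the formyl ester does not govern the ring closure, so that the epimer with hydroxyl cis to methyl forms in quantity. The fallback replaces stereoselective ring closure by separation and recycling. It sets out from 8: the cyclization mixture is separated on silica into 11 and the carbinol epimer F5. F5 is oxidized with MnO2 to the dienone F6. Luche reduction (NaBH4, CeCl3, MeOH, −78 °C), in which axial hydride delivery to the conformer with the smaller ester group axial should favour hydroxyl cis to ester, returns 11 together with F5 for a second separation; 11 re-enters at step 7.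

Step 2. What may go wrong: low enantiotopic-group selectivity of the esterase, giving a half-ester of insufficient optical purity. The fallback replaces desymmetrization by classical resolution. It sets out from 3: KOH (1 equiv) in MeOH at 25 °C hydrolyses one ester and removes the alkynyl silyl group to give the racemic half-ester F7. Crystallization with 1-phenylethylamine (whichever enantiomer gives the less soluble salt of the R acid) provides the salt F8. Acidification frees the (R)-half-ester F9, and reduction with LiBEt3H as in step 3 returns 6.

Further compounds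
F1 | step 13 | ring A carbinol epimer of 20 (ring A hydroxyl trans to methyl) | CC[Si](CC)(CC)OC[C@]1(C)CCC/C(=C/CC/C=C2/CCC[C@](C)(C(=O)OC)[C@@H]2O[Si](C)(C)C(C)(C)C)[C@@H]1O
F2 | step 13 | ring A enone (ring A carbinol of 20 oxidized to the ketone, Z alkylidene kept) | CC[Si](CC)(CC)OC[C@]1(C)CCC/C(=C/CC/C=C2/CCC[C@](C)(C(=O)OC)[C@@H]2O[Si](C)(C)C(C)(C)C)C1=O
F3 | step 13 | hydroxymethyl enone (F2 without the triethylsilyl group) | OC[C@]1(C)CCC/C(=C/CC/C=C2/CCC[C@](C)(C(=O)OC)[C@@H]2O[Si](C)(C)C(C)(C)C)C1=O
F4 | step 13 | ring A 1,3-diol (ring hydroxyl trans to CH2OH, cis to methyl) | OC[C@]1(C)CCC/C(=C/CC/C=C2/CCC[C@](C)(C(=O)OC)[C@@H]2O[Si](C)(C)C(C)(C)C)[C@H]1O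
F5 | step 6 | methyl (1S,2S,3Z)-2-hydroxy-1-methyl-3-(prop-2-en-1-ylidene)cyclohexane-1-carboxylate | C=C/C=C1/CCC[C@](C)(C(=O)OC)[C@H]1O
F6 | step 6 | methyl (1S,3Z)-1-methyl-2-oxo-3-(prop-2-en-1-ylidene)cyclohexane-1-carboxylate | C=C/C=C1/CCC[C@](C)(C(=O)OC)C1=O
F7 | step 2 | racemic 2-(methoxycarbonyl)-2-methylhept-6-ynoic acid | OC(=O)C(C)(CCCC#C)C(=O)OC
F8 | step 2 | 1-phenylethylammonium (R)-2-(methoxycarbonyl)-2-methylhept-6-ynoate (amine stereochemistry not shown) | CC([NH3+])c1ccccc1.[O-]C(=O)[C@@](C(=O)OC)(C)CCCC#C
F9 | step 2 | (R)-2-(methoxycarbonyl)-2-methylhept-6-ynoic acid | OC(=O)[C@@](C(=O)OC)(C)CCCC#C
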